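0.0196 M h⁻¹ of target was the number I carried: the mean pace, meaning the molar concentration of target at the last reading, divided by the time of that reading and averaged over the earlier runs.

| flask | solid substrate | remark | time |
|---|---|---|---|
| south | 0.27 M | run made earlier |  |
| south-west | 0.42 M | run made earlier |  |
| north | 0.75 M | run made earlier |  |
| Thursday's | 0.50 M |  | 6.0 h |
| Sunday's | 0.80 M |  | 6.0 h |
| Wednesday's | 0.25 M |  | 6.0 h |
| Saturday's | 0.40 M |  | 6.0 h |

| south: time / h | south: target / % | south-west: time / h | south-west: target / % | north: time / h | north: target / % |
|---|---|---|---|---|---|
| 1.33 | 12.4 | 1.33 | 8.3 | 0.500 | 2.1 |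
| 2.50 | 23.6 | 2.50 | 14.7 | 1.50 | 6.1 |
| 4.00 | 30.2 | 4.00 | 19.0 | 3.00 | 10.0 |
| 5.00 | 36.3 | 5.00 | 23.5 | 4.00 | 11.0 |
| 6.00 | 42.8 | 6.00 | 29.2 | 6.00 | 15.2 |

(readings scatter by 1 percentage point)

- given per volume of solution although it is solid: solid substrate
- at the start none of the solid substrate is in solution
- what has only dissolved of solid substrate counts as not reacted

- the flasks put in order of amount of target, in percent of the solid substrate charged, best first, at 6.0 h (Thursday's / Sunday's / Wednesday's / Saturday's)
- the amount of target, in percent of the solid substrate charged of the flask you put first, at 6.0 h
- the amount of target, in percent of the solid substrate charged of the flask you put last, at 6.0 h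

I built the flask up one process at a time. First I took a single process, target appearing at a pace blind to the charge (apparent zero order in the charge), so that the percent is pace times time over charge. At 6.00 h this line passed 0.68 percentage points above south, 1.2 points below south-west and 0.45 points above north, against a scatter of 1 point.

Then I added the end of the solid, since the line can hold only while solid lasts. For Wednesday's it asked 47.0 % of the charge as target. South, with a similar charge, still read a gain of 6.5 points in its last hour where the line gives 7.2 points, so I left my number unchanged.

Last came the bend of the curve. South's first stretch read 0.0252 M h⁻¹, faster than the mean, so the pace is a mean over a curve. But the four flasks are read at 6.0 h, the time of the last readings, so the bend already lies inside the mean.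

I committed to 47.0 % for Wednesday's and 14.7 % for Sunday's. The forecast, which weighted the runs where my mean did not, stood lower: Wednesday's > Saturday's > Thursday's > Sunday's, with 46.5 % and 14.5 %, on the reading that “Target formed therefore doesn't depend on the charge”.

The simulation gave Wednesday's > Saturday's > Thursday's > Sunday's, with 46.1 % and 14.4 %, from this mechanism:

    released group → by-product carried off (k = 4.20 × 10⁻⁵ s⁻¹)
    target + released group → side product (k = 7.40 × 10⁻⁶ M⁻¹ s⁻¹)
    solid substrate ⇌ starting material, rate k3*(cs3 - [starting material]) while solid is left; crystals form when [starting material] > cs3 (solubility = 0.710 M, k = 1.60 × 10⁻⁵ s⁻¹)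
    starting material ⇌ target + released group (K = 0.0770 M, k = 0.00130 s⁻¹)

Wednesday's still held 9.17 % of its charge as solid substrate at 6.00 h. The result of Wednesday's gives a mean pace of 0.0192 M h⁻¹, and Sunday's gives 0.0192 M h⁻¹. For the flask like Sunday's but charged with 0.32 M, my pace asked 36.7 %, and that flask gave 36.0 %.

(The runs were generated by integration for substances that don't exist; noise was put on by code.)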